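## Plan

- Retrosynthesis: cut O1–C2 (ring C, Mitsunobu etherification), then C4a–C5 (ring A, Claisen cyclisation of a linear 3,5,7-triketo ester), then the C4–C4a chain bond (acylation of a triketide trianion), then C2–C3 (hydroxymethylation of an arylacetyl imide), and last the pyran ring of ring B (propargyl Claisen cascade).
- Enabling feature: ring A is a phloroglucinol, with oxygen on C5, C7 and C8a and the acyl carbon C4 on C4a. This is the aromatic ring an acyl-triacetate chain gives when its C4a carbon closes onto the ester carbon that becomes C5.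
- Forward order: chromene on the ring B arylacetic acid, then C3 with its CH2O arm (C2), then the chain joined through C4–C4a, then ring A (C4a–C5), then ring C (O1–C2), then desilylation.
- Stereochemistry: the only centre, C3 (R), is set by an Evans titanium-enolate hydroxymethylation on the (S)-4-benzyloxazolidin-2-one imide and is then only carried; later steps are chosen to keep its C–H non-acidic.

Key step: step 11

Abbreviations: TIPS = triisopropylsilyl, TBS = tert-butyldimethylsilyl, Ar = 2,2-dimethyl-5-(TIPS-oxy)-2H-chromen-8-yl.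
Remark: the polyketo compounds 20 and 21 are drawn as keto tautomers although they exist largely as enols or metal chelates; C2–C8a are isoflavanone locants, and chain locants refer to nonanoate 20.

## Route

Step 1
Reactants: 1 2,4-dihydroxyphenylacetic acid
Product: 2 methyl 2-(2,4-dihydroxyphenyl)acetate
Conditions: MeOH, H2SO4 (cat.), reflux
Reagents that add atoms: methanol, CO
Why: Fischer esterification in excess methanol should drive the acid (and any lactone formed with the ortho hydroxyl) to the methyl ester, which masks the carboxyl group during the two phenol functionalisations.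

Step 2
Reactants: 2 methyl 2-(2,4-dihydroxyphenyl)acetate
Product: 3 methyl 2-[2-hydroxy-4-(TIPS-oxy)phenyl]acetate
Conditions: TIPSCl (1.05 equiv), imidazole, CH2Cl2, 0 °C
Reagents that add atoms: triisopropylsilyl chloride, CC(C)[Si](Cl)(C(C)C)C(C)C
Why: Regioselective phenol silylation, in which the bulky chloride should take the open 4-hydroxyl rather than the 2-hydroxyl, which is flanked by the CH2CO2Me arm and hydrogen-bonded to its carbonyl.

Step 3
Reactants: 3 methyl 2-[2-hydroxy-4-(TIPS-oxy)phenyl]acetate; 4 3-chloro-3-methylbut-1-yne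
Product: 5 methyl 2-[2-(2-methylbut-3-yn-2-yloxy)-4-(TIPS-oxy)phenyl]acetate
Conditions: DBU, CuCl2·2H2O (cat.), MeCN, 0 °C
Reagents that add atoms: none
Why: Copper-catalysed propargylic etherification of a phenol with a tertiary propargylic chloride, which places the dimethylpropargyl group on the only free phenol, the oxygen that becomes the pyran oxygen.

Step 4
Reactants: 5 methyl 2-[2-(2-methylbut-3-yn-2-yloxy)-4-(TIPS-oxy)phenyl]acetate
Product: 8 methyl 2-[2,2-dimethyl-5-(TIPS-oxy)-2H-chromen-8-yl]acetate, via ortho-allenylphenol 6 (not isolated), via ortho-quinone methide 7 (not isolated)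
Conditions: N,N-diethylaniline, 180 °C, Ar
Reagents that add atoms: none
Why: Aromatic propargyl Claisen rearrangement to the only free ortho carbon (the other carries the acetate arm), then enolisation to 6, 1,5-hydrogen shift to 7 and oxa-6π electrocyclisation, the standard cascade to 2,2-dimethyl-2H-chromenes, with the regiochemistry fixed by the position of the ether.

Step 5
Reactants: 8 methyl 2-[2,2-dimethyl-5-(TIPS-oxy)-2H-chromen-8-yl]acetate
Product: 9 2-[2,2-dimethyl-5-(TIPS-oxy)-2H-chromen-8-yl]acetic acid
Conditions: LiOH·H2O, THF/H2O, 0 °C; then 1 M HCl to pH 4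
Reagents that add atoms: lithium hydroxide, [Li+].[OH-]
Why: Saponification of an unhindered methyl arylacetate is fast at 0 °C, whereas hydroxide attack on the hindered aryl TIPS ether next to the chromene C4–H is slow, so the ester should be cleaved selectively.

Step 6
Reactants: 9 2-[2,2-dimethyl-5-(TIPS-oxy)-2H-chromen-8-yl]acetic acid; 10 (S)-4-benzyloxazolidin-2-one
Product: 12 (S)-4-benzyl-3-(2-Ar-acetyl)oxazolidin-2-one, via mixed pivalic anhydride 11 (not isolated)
Conditions: PivCl, Et3N, THF, −20 °C; then 10, LiCl, rt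
Reagents that add atoms: none
Why: N-acylation of the oxazolidinone auxiliary through the mixed pivalic anhydride under LiCl/Et3N activation, which needs no strong base and so avoids ketene formation from the arylacetyl unit.

Step 7
Reactants: 12 (S)-4-benzyl-3-(2-Ar-acetyl)oxazolidin-2-one
Product: 14 (S)-4-benzyl-3-[(R)-2-Ar-3-hydroxypropanoyl]oxazolidin-2-one, via chlorotitanium Z-enolate 13 (not isolated)
Conditions: TiCl4, i-Pr2NEt, CH2Cl2, 0 °C; then 1,3,5-trioxane, TiCl4, 0 °C; aq. NH4Cl
Reagents that add atoms: 1,3,5-trioxane, C1OCOCO1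
Why: Evans titanium-enolate hydroxymethylation, in which TiCl4-activated formaldehyde attacks the chelated Z-enolate 13 on the face away from the benzyl group of the (S)-auxiliary and so sets the (R)-configuration of the future C3, the enolate being far more nucleophilic than the chromene alkene or arene at 0 °C.

Step 8
Reactants: 14 (S)-4-benzyl-3-[(R)-2-Ar-3-hydroxypropanoyl]oxazolidin-2-one
Product: 15 (R)-2-Ar-3-hydroxy-N-methoxy-N-methylpropanamide
Conditions: AlMe3, MeNH(OMe)·HCl, CH2Cl2, −15 → 0 °C; Rochelle salt work-up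
Reagents that add atoms: N,O-dimethylhydroxylamine hydrochloride, Cl.CNOC
Why: Weinreb transamination of a β-hydroxy imide with the aluminium amide reagent, in which the free hydroxyl directs attack to the exocyclic carbonyl, the auxiliary is released and the α-centre is not epimerised.

Step 9
Reactants: 15 (R)-2-Ar-3-hydroxy-N-methoxy-N-methylpropanamide
Product: 16 (R)-3-(TBS-oxy)-2-Ar-N-methoxy-N-methylpropanamide
Conditions: TBSCl, imidazole, DMF, rt
Reagents that add atoms: tert-butyldimethylsilyl chloride, CC(C)(C)[Si](C)(C)Cl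
Why: Standard silylation of a primary alcohol, where the TBS ether prevents hemiketal formation with the later chain carbonyls and retro-aldol loss of formaldehyde, and can later be removed by mild acid beside the aryl TIPS ether.

Step 10
Reactants: 16 (R)-3-(TBS-oxy)-2-Ar-N-methoxy-N-methylpropanamide; 17 methyl 3,5-dioxohexanoate
Product: 20 methyl (R)-9-(TBS-oxy)-8-Ar-3,5,7-trioxononanoate, via trilithium trianion 18 (not isolated), via tetrahedral amide adduct 19 (not isolated)
Conditions: 17, LiN(i-Pr)2 (3.2 equiv), THF, −78 → 0 °C; then 16 (0.5 equiv), −78 → −20 °C; AcOH, pH 5 buffer; crude 20 used at once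
Reagents that add atoms: none
Why: Terminal acylation of a 1,3,5-tricarbonyl trianion (polyanion Claisen condensation), in which the last-formed carbanion of 18 adds to the Weinreb amide, the chelated adduct 19 keeps the new ketone masked until the acidic quench, and allylic 1,3-strain in the tertiary amide holds the stereocentre C–H in the amide plane so that it should resist deprotonation.

Step 11
Reactants: 20 methyl (R)-9-(TBS-oxy)-8-Ar-3,5,7-trioxononanoate
Product: 22 (R)-3-(TBS-oxy)-2-Ar-1-(2,4,6-trihydroxyphenyl)propan-1-one, via cyclic triketone 21 (not isolated)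
Conditions: Mg(OMe)2, MeOH, rt; then cold 1 M HCl to pH 4
Reagents that add atoms: none
Why: Mg(OMe)2 turns 20 into a magnesium-chelated polyenolate in which every ketone oxygen is an enolate oxygen, so chain carbon C6 (future C4a) attacks the only remaining electrophile, the ester carbon C1 (future C5), methoxide leaves and triketone 21 tautomerises irreversibly to the phloroglucinol. The closest known reaction is the base-mediated Claisen (Dieckmann-type) cyclisation of 3,5,7-triketo esters to acylphloroglucinols, the folding used by chalcone synthase. Ring A closes in the 6-exo-trig mode, the enolate carbon adding to an ester carbonyl whose C=O lies outside the new ring. No stereocentre is formed; the existing one (chain C8, future C3) should survive because its neighbouring carbonyl C7 is locked in the chelated C5–C7 diketonate before cyclisation and conjugated to the ring A phenoxides afterwards, so removing the C8 proton would need a further, unfavourable charge next to the aryl group. The selectivity needed is Claisen over aldol folding (C2 onto C7) and over lactonisation: the aldol acceptor C7 is both enolised and flanked by the branched C8, and pyrone formation is reversible in methanol while aromatisation is not. Both silyl ethers should tolerate the weakly nucleophilic magnesium methoxide at room temperature.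

Step 12
Reactants: 22 (R)-3-(TBS-oxy)-2-Ar-1-(2,4,6-trihydroxyphenyl)propan-1-one
Product: 23 (R)-2-Ar-3-hydroxy-1-(2,4,6-trihydroxyphenyl)propan-1-one
Conditions: PPTS, MeOH, rt
Reagents that add atoms: none
Why: Acid-catalysed methanolysis cleaves a primary alkyl TBS ether much faster than an acid-stable aryl TIPS ether, and the mild non-basic medium should leave the C–H next to the ketone and the chromene untouched.

Step 13
Reactants: 23 (R)-2-Ar-3-hydroxy-1-(2,4,6-trihydroxyphenyl)propan-1-one
Product: 25 (R)-3-Ar-5,7-dihydroxychroman-4-one, via alkoxyphosphonium phenoxide 24 (not isolated)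
Conditions: PPh3, DIAD, THF (0.01 M), 0 °C → rt
Reagents that add atoms: none
Why: Intramolecular Mitsunobu etherification, in which either of the two equivalent ortho phenoxides of ring A displaces the primary alkoxyphosphonium of 24 in a 6-exo-tet closure of O1–C2, high dilution disfavours intermolecular alkylation of the 7-hydroxyl, and the stereocentre is not a reacting centre (this closure is known for 3-hydroxy-2-aryl-1-(2-hydroxyaryl)propan-1-ones with retention of configuration).

Step 14
Reactants: 25 (R)-3-Ar-5,7-dihydroxychroman-4-one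
Product: 26 (R)-5,7-dihydroxy-3-(5-hydroxy-2,2-dimethyl-2H-chromen-8-yl)chroman-4-one
Conditions: TBAF, AcOH (1:1), THF, 0 °C
Reagents that add atoms: none
Why: Fluoride cleavage of an aryl silyl ether, buffered with acetic acid so that the medium stays non-basic and the labile C3 centre between ketone and aryl ring is neither epimerised nor the chromanone ring opened.

## Compound list

1 | 2,4-dihydroxyphenylacetic acid | OC(=O)Cc1ccc(O)cc1O | starting material
2 | methyl 2-(2,4-dihydroxyphenyl)acetate | COC(=O)Cc1ccc(O)cc1O | intermediate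
3 | methyl 2-[2-hydroxy-4-(triisopropylsilyloxy)phenyl]acetate | COC(=O)Cc1ccc(O[Si](C(C)C)(C(C)C)C(C)C)cc1O | intermediate
4 | 3-chloro-3-methylbut-1-yne | CC(C)(Cl)C#C | starting material
5 | methyl 2-[2-(2-methylbut-3-yn-2-yloxy)-4-(triisopropylsilyloxy)phenyl]acetate | COC(=O)Cc1ccc(O[Si](C(C)C)(C(C)C)C(C)C)cc1OC(C)(C)C#C | intermediate
6 | methyl 2-[2-hydroxy-3-(3-methylbuta-1,2-dienyl)-4-(triisopropylsilyloxy)phenyl]acetate | COC(=O)Cc1ccc(O[Si](C(C)C)(C(C)C)C(C)C)c(C=C=C(C)C)c1O | intermediate (not isolated)
7 | methyl 2-[5-(3-methylbut-2-en-1-ylidene)-6-oxo-4-(triisopropylsilyloxy)cyclohexa-1,3-dien-1-yl]acetate | COC(=O)CC1=CC=C(O[Si](C(C)C)(C(C)C)C(C)C)C(=CC=C(C)C)C1=O | intermediate (not isolated)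
8 | methyl 2-[2,2-dimethyl-5-(triisopropylsilyloxy)-2H-chromen-8-yl]acetate | COC(=O)Cc1ccc(O[Si](C(C)C)(C(C)C)C(C)C)c2C=CC(C)(C)Oc12 | intermediate
9 | 2-[2,2-dimethyl-5-(triisopropylsilyloxy)-2H-chromen-8-yl]acetic acid | OC(=O)Cc1ccc(O[Si](C(C)C)(C(C)C)C(C)C)c2C=CC(C)(C)Oc12 | intermediate
10 | (S)-4-benzyloxazolidin-2-one | O=C1N[C@@H](Cc2ccccc2)CO1 | starting material
11 | 2-[2,2-dimethyl-5-(triisopropylsilyloxy)-2H-chromen-8-yl]acetic pivalic anhydride | CC(C)(C)C(=O)OC(=O)Cc1ccc(O[Si](C(C)C)(C(C)C)C(C)C)c2C=CC(C)(C)Oc12 | intermediate (not isolated)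
12 | (S)-4-benzyl-3-{2-[2,2-dimethyl-5-(triisopropylsilyloxy)-2H-chromen-8-yl]acetyl}oxazolidin-2-one | O=C(Cc1ccc(O[Si](C(C)C)(C(C)C)C(C)C)c2C=CC(C)(C)Oc12)N1[C@@H](Cc2ccccc2)COC1=O | intermediate
13 | trichlorotitanium (Z)-enolate of 12 | Cl[Ti](Cl)(Cl)O/C(=C\c1ccc(O[Si](C(C)C)(C(C)C)C(C)C)c2C=CC(C)(C)Oc12)N1[C@@H](Cc2ccccc2)COC1=O | intermediate (not isolated)
14 | (S)-4-benzyl-3-{(R)-2-[2,2-dimethyl-5-(triisopropylsilyloxy)-2H-chromen-8-yl]-3-hydroxypropanoyl}oxazolidin-2-one | OC[C@@H](c1ccc(O[Si](C(C)C)(C(C)C)C(C)C)c2C=CC(C)(C)Oc12)C(=O)N1[C@@H](Cc2ccccc2)COC1=O | intermediate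
15 | (R)-2-[2,2-dimethyl-5-(triisopropylsilyloxy)-2H-chromen-8-yl]-3-hydroxy-N-methoxy-N-methylpropanamide | OC[C@@H](c1ccc(O[Si](C(C)C)(C(C)C)C(C)C)c2C=CC(C)(C)Oc12)C(=O)N(C)OC | intermediate
16 | (R)-3-(tert-butyldimethylsilyloxy)-2-[2,2-dimethyl-5-(triisopropylsilyloxy)-2H-chromen-8-yl]-N-methoxy-N-methylpropanamide | CC(C)(C)[Si](C)(C)OC[C@@H](c1ccc(O[Si](C(C)C)(C(C)C)C(C)C)c2C=CC(C)(C)Oc12)C(=O)N(C)OC | intermediate
17 | methyl 3,5-dioxohexanoate | COC(=O)CC(=O)CC(C)=O | starting material
18 | trilithium trianion of methyl 3,5-dioxohexanoate | [Li+].[Li+].[Li+].COC(=O)[CH-]C(=O)[CH-]C(=O)[CH2-] | intermediate (not isolated)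
19 | trilithium salt of the N-methoxy-N-methyl hemiaminal alkoxide from addition of 18 to 16 | [Li+].[Li+].[Li+].COC(=O)[CH-]C(=O)[CH-]C(=O)CC([O-])(N(C)OC)[C@@H](CO[Si](C)(C)C(C)(C)C)c1ccc(O[Si](C(C)C)(C(C)C)C(C)C)c2C=CC(C)(C)Oc12 | intermediate (not isolated)
20 | methyl (R)-9-(tert-butyldimethylsilyloxy)-8-[2,2-dimethyl-5-(triisopropylsilyloxy)-2H-chromen-8-yl]-3,5,7-trioxononanoate | COC(=O)CC(=O)CC(=O)CC(=O)[C@@H](CO[Si](C)(C)C(C)(C)C)c1ccc(O[Si](C(C)C)(C(C)C)C(C)C)c2C=CC(C)(C)Oc12 | intermediate
21 | 2-{(R)-3-(tert-butyldimethylsilyloxy)-2-[2,2-dimethyl-5-(triisopropylsilyloxy)-2H-chromen-8-yl]propanoyl}cyclohexane-1,3,5-trione | O=C1CC(=O)C(C(=O)[C@@H](CO[Si](C)(C)C(C)(C)C)c2ccc(O[Si](C(C)C)(C(C)C)C(C)C)c3C=CC(C)(C)Oc23)C(=O)C1 | intermediate (not isolated)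
22 | (R)-3-(tert-butyldimethylsilyloxy)-2-[2,2-dimethyl-5-(triisopropylsilyloxy)-2H-chromen-8-yl]-1-(2,4,6-trihydroxyphenyl)propan-1-one | Oc1cc(O)c(C(=O)[C@@H](CO[Si](C)(C)C(C)(C)C)c2ccc(O[Si](C(C)C)(C(C)C)C(C)C)c3C=CC(C)(C)Oc23)c(O)c1 | intermediate
23 | (R)-2-[2,2-dimethyl-5-(triisopropylsilyloxy)-2H-chromen-8-yl]-3-hydroxy-1-(2,4,6-trihydroxyphenyl)propan-1-one | Oc1cc(O)c(C(=O)[C@@H](CO)c2ccc(O[Si](C(C)C)(C(C)C)C(C)C)c3C=CC(C)(C)Oc23)c(O)c1 | intermediate
24 | alkoxytriphenylphosphonium phenoxide zwitterion of 23 | Oc1cc(O)c(C(=O)[C@@H](CO[P+](c2ccccc2)(c2ccccc2)c2ccccc2)c2ccc(O[Si](C(C)C)(C(C)C)C(C)C)c3C=CC(C)(C)Oc23)c([O-])c1 | intermediate (not isolated)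
25 | (R)-3-[2,2-dimethyl-5-(triisopropylsilyloxy)-2H-chromen-8-yl]-5,7-dihydroxychroman-4-one | CC1(C)C=Cc2c(O[Si](C(C)C)(C(C)C)C(C)C)ccc([C@@H]3COc4cc(O)cc(O)c4C3=O)c2O1 | intermediate
26 | (R)-5,7-dihydroxy-3-(5-hydroxy-2,2-dimethyl-2H-chromen-8-yl)chroman-4-one | CC1(C)C=Cc2c(O)ccc([C@@H]3COc4cc(O)cc(O)c4C3=O)c2O1 | target

## Step count and risks

Total steps: 14. Longest linear sequence: 14 steps (1 to 26); 4, 10 and 17 enter as purchased materials.

Steps most likely to fail:

Step 11. The process to fear is base-induced loss of configuration at chain C8, by enolisation toward the aryl-bearing carbon or by β-elimination of silanolate and re-addition, during or after folding; folding in the aldol sense is the second concern. The fallback builds ring A from a preformed phloroglucinol; it sets out from 16 and comes back at 23. Phloroglucinol is converted with MOMCl and i-Pr2NEt into 1,3,5-tris(methoxymethoxy)benzene F1. Lithiation of F1 between two MOM ethers with n-BuLi in THF at 0 °C gives 2,4,6-tris(methoxymethoxy)phenyllithium F2. Addition of F2 to Weinreb amide 16 at −78 °C should give, through a stable chelated adduct, (R)-3-(TBS-oxy)-2-Ar-1-[2,4,6-tris(methoxymethoxy)phenyl]propan-1-one F3. HCl in MeOH at rt to 40 °C should then remove the three MOM groups and the primary TBS ether in one operation, with the aryl TIPS ether and the chromene remaining, to give 23.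

Step 10. The processes to fear are proton transfer from the amide α-carbon to the aggregated trianion outrunning addition at the hindered carbonyl (with loss of configuration or of silanolate), N–O cleavage of the Weinreb amide, and uncontrolled cyclisation of the triketo ester during isolation. The fallback joins the chain in two stages; it sets out from 16 and comes back at 20. The small lithium enolate of methyl acetate (MeOAc, LiN(i-Pr)2, THF, −78 °C) should add to 16 to give methyl (R)-5-(TBS-oxy)-4-Ar-3-oxopentanoate F4. NaH converts F4 into the sodium enolate of methyl (R)-5-(TBS-oxy)-4-Ar-3-oxopentanoate F5, which places the carbonyl next to the stereocentre in an enolate and so shields that C–H. The dianion of methyl acetoacetate (NaH, then n-BuLi, THF, 0 °C) is then acylated at its terminal carbon by the ester carbonyl of F5 (0 °C → rt), a polyanion Claisen condensation with a β-keto ester monoanion, and acidic quench returns 20.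

Step 13. The processes to fear are elimination of the activated primary oxygen across C2–C3 through the ketone followed by oxa-Michael re-closure, which would erase the C3 configuration, and intermolecular alkylation of the 7-hydroxyl or of the hydrazide. The fallback separates activation from ring closure; it sets out from 23 and comes back at 25. Appel bromination (PPh3, CBr4, CH2Cl2, 0 °C) should convert only the primary alcohol into (S)-3-bromo-2-Ar-1-(2,4,6-trihydroxyphenyl)propan-1-one F6 (same spatial arrangement, descriptor changed by the bromine). NaHCO3 in acetone/DMF at rt then ionises only the acidic ortho hydroxyl of the acylphloroglucinol, and its phenoxide closes O1–C2 by a 6-exo-tet Williamson displacement to give 25.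

Further compounds
F1 | step 11 | 1,3,5-tris(methoxymethoxy)benzene | COCOc1cc(OCOC)cc(OCOC)c1
F2 | step 11 | 2,4,6-tris(methoxymethoxy)phenyllithium | [Li]c1c(OCOC)cc(OCOC)cc1OCOC
F3 | step 11 | (R)-3-(tert-butyldimethylsilyloxy)-2-[2,2-dimethyl-5-(triisopropylsilyloxy)-2H-chromen-8-yl]-1-[2,4,6-tris(methoxymethoxy)phenyl]propan-1-one | COCOc1cc(OCOC)c(C(=O)[C@@H](CO[Si](C)(C)C(C)(C)C)c2ccc(O[Si](C(C)C)(C(C)C)C(C)C)c3C=CC(C)(C)Oc23)c(OCOC)c1
F4 | step 10 | methyl (R)-5-(tert-butyldimethylsilyloxy)-4-[2,2-dimethyl-5-(triisopropylsilyloxy)-2H-chromen-8-yl]-3-oxopentanoate | COC(=O)CC(=O)[C@@H](CO[Si](C)(C)C(C)(C)C)c1ccc(O[Si](C(C)C)(C(C)C)C(C)C)c2C=CC(C)(C)Oc12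
F5 | step 10 | sodium enolate of methyl (R)-5-(tert-butyldimethylsilyloxy)-4-[2,2-dimethyl-5-(triisopropylsilyloxy)-2H-chromen-8-yl]-3-oxopentanoate | [Na+].COC(=O)C=C([O-])[C@@H](CO[Si](C)(C)C(C)(C)C)c1ccc(O[Si](C(C)C)(C(C)C)C(C)C)c2C=CC(C)(C)Oc12
F6 | step 13 | (S)-3-bromo-2-[2,2-dimethyl-5-(triisopropylsilyloxy)-2H-chromen-8-yl]-1-(2,4,6-trihydroxyphenyl)propan-1-one | Oc1cc(O)c(C(=O)[C@@H](CBr)c2ccc(O[Si](C(C)C)(C(C)C)C(C)C)c3C=CC(C)(C)Oc23)c(O)c1
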